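**Strategy**

The route rests on cutting the bond between C1 of the guaiacyl ring and the benzylic CH2 of the ethylene bridge. Read backwards, the bridge together with C2=C3–C4=O of the 4H-chromen-4-one ring is a linear dienone whose δ-carbon is that CH2, so the precursor is 2-ethenyl-6,7-dimethoxychromone. A rhodium-catalysed 1,6-conjugate addition of the unprotected 4-hydroxy-3-methoxyphenylboronic pinacol ester to this vinylogous enone forms the aryl–CH2 bond, leaves the CH2CH2 bridge at the correct oxidation level and gives the target directly, without protecting groups or redox adjustment. The vinylchromone comes in three steps from 2'-hydroxy-4',5'-dimethoxyacetophenone.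

Key step: step 4

Remark: the target has no stereocentre, so no stereocontrol is needed; compounds 1 and 6 are taken as commercially available, and chromone numbering is O1, C2, C3, C4(=O).

**Route**

Step 1
Reactants: 1 2'-hydroxy-4',5'-dimethoxyacetophenone
Product: 3 6,7-dimethoxy-2-methyl-4H-chromen-4-one, via 1-(2-hydroxy-4,5-dimethoxyphenyl)butane-1,3-dione 2 (not isolated)
Conditions: NaH (4 equiv), EtOAc, THF, reflux; then conc. HCl, AcOH, 90 °C
Reagents that add atoms: ethyl acetate, CCOC(C)=O
Why: Claisen condensation of the phenoxide-enolate of 1 with ethyl acetate should give diketone 2, whose phenol adds to the distal carbonyl and dehydrates under acid to close the 4-pyranone (classical chromone synthesis by Claisen condensation and cyclodehydration).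

Step 2
Reactants: 3 6,7-dimethoxy-2-methyl-4H-chromen-4-one
Product: 4 6,7-dimethoxy-4-oxo-4H-chromene-2-carbaldehyde
Conditions: SeO2 (1.5 equiv), xylene, reflux
Reagents that add atoms: selenium dioxide, O=[Se]=O
Why: Riley oxidation; the C2 methyl is the vinylogous α-position of the C4 carbonyl, so SeO2 should oxidise it selectively to the aldehyde while the aryl methyl ethers stay untouched.

Step 3
Reactants: 4 6,7-dimethoxy-4-oxo-4H-chromene-2-carbaldehyde
Product: 5 2-ethenyl-6,7-dimethoxy-4H-chromen-4-one
Conditions: Ph3PCH3Br, KOtBu, THF, 0 °C; then 4, −78 °C to 0 °C; product kept cold with a trace of BHT and used promptly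
Reagents that add atoms: methyltriphenylphosphonium bromide, C[P+](c1ccccc1)(c1ccccc1)c1ccccc1.[Br-]
Why: Wittig methylenation; the aldehyde is far more electrophilic than the vinylogous-ester C4 carbonyl, so the non-stabilised ylide at low temperature should convert only the CHO group into the vinyl group.

Step 4
Reactants: 5 2-ethenyl-6,7-dimethoxy-4H-chromen-4-one; 6 2-methoxy-4-(4,4,5,5-tetramethyl-1,3,2-dioxaborolan-2-yl)phenol (1.5 equiv)
Product: 7 2-[2-(4-hydroxy-3-methoxyphenyl)ethyl]-6,7-dimethoxy-4H-chromen-4-one (target)
Conditions: [Rh(cod)OH]2 (3 mol %), 1,4-dioxane/H2O (10:1), 60 °C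
Reagents that add atoms: none
Why: Transmetalation of the aryl group of 6 from boron to a Rh(I)–OH species gives an aryl-rhodium that carbometalates the exocyclic vinyl group of 5 with aryl delivery to the terminal CH2, and the resulting rhodium dienolate (delocalised over the former vinyl CH, C2, C3, C4 and the carbonyl O) is protonated by water at the carbon next to C2, which restores the 4-pyranone and returns Rh–OH. The closest known reaction type is the Hayashi–Miyaura rhodium-catalysed conjugate addition of arylboron reagents in its 1,6-mode to dienones and dienoates and to alkenyl heteroarenes. No ring is closed and no stereocentre is formed. The step needs δ- over β-selectivity, which the substrate secures because C2 is fully substituted and deactivated as a vinylogous ester carbon while the δ-carbon is an unhindered terminal CH2. It also needs protonolysis to outrun β-hydride elimination, which the aqueous medium and the O-bound dienolate form favour; the free phenol should be tolerated because no strong base is required.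

**Compound list**

1 | 1-(2-hydroxy-4,5-dimethoxyphenyl)ethan-1-one (2'-hydroxy-4',5'-dimethoxyacetophenone) | CC(=O)c1cc(OC)c(OC)cc1O | starting material
2 | 1-(2-hydroxy-4,5-dimethoxyphenyl)butane-1,3-dione | CC(=O)CC(=O)c1cc(OC)c(OC)cc1O | intermediate
3 | 6,7-dimethoxy-2-methyl-4H-chromen-4-one | Cc1cc(=O)c2cc(OC)c(OC)cc2o1 | intermediate
4 | 6,7-dimethoxy-4-oxo-4H-chromene-2-carbaldehyde | O=Cc1cc(=O)c2cc(OC)c(OC)cc2o1 | intermediate
5 | 2-ethenyl-6,7-dimethoxy-4H-chromen-4-one | C=Cc1cc(=O)c2cc(OC)c(OC)cc2o1 | intermediate
6 | 2-methoxy-4-(4,4,5,5-tetramethyl-1,3,2-dioxaborolan-2-yl)phenol | COc1cc(B2OC(C)(C)C(C)(C)O2)ccc1O | starting material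
7 | 2-[2-(4-hydroxy-3-methoxyphenyl)ethyl]-6,7-dimethoxy-4H-chromen-4-one | COc1cc(CCc2cc(=O)c3cc(OC)c(OC)cc3o2)ccc1O | target

**Step count**

Total steps: 4. Longest linear sequence: 4 steps (1 → 3 → 4 → 5 → 7); 6 enters in the last step.

**Steps most likely to fail**

Step 4. Three processes may compete with the 1,6-addition: protodeboronation of the electron-rich arylboronate before carborhodation, reversible oxa-Michael addition of the phenol to the vinyl group, and β-hydride elimination from the alkylrhodium intermediate to a styryl product. The fallback sets out from 5 and forms the same bond by a Mizoroki–Heck reaction with commercial 4-bromo-2-methoxyphenol (COc1cc(Br)ccc1O; Pd(OAc)2, P(o-tol)3, Et3N, DMF, 100 °C). This should give (E)-2-[2-(4-hydroxy-3-methoxyphenyl)ethenyl]-6,7-dimethoxy-4H-chromen-4-one F1. Hydrogenation of its exocyclic disubstituted double bond (H2, 1 atm, Pd/C, EtOAc, rt, stopped after one equivalent), which should be reduced faster than the pyranone C2=C3 bond, comes back to the route at 7.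

Step 3. The ylide may add in a conjugate sense at C2 of the chromone, and the vinylchromone may dimerise or polymerise during isolation. The fallback sets out from 3 and avoids both the aldehyde and the ylide. Lateral deprotonation of the C2 methyl (LDA, THF, −78 °C) and Mannich reaction with dimethylmethyleneammonium iodide should give 2-[2-(dimethylamino)ethyl]-6,7-dimethoxy-4H-chromen-4-one F2. Quaternisation with MeI (acetone, rt) gives 2-(6,7-dimethoxy-4-oxo-4H-chromen-2-yl)-N,N,N-trimethylethan-1-aminium iodide F3, a storable salt. Elimination with aqueous NaHCO3/CH2Cl2 just before use comes back to the route at 5.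

Step 2. Over-oxidation of the aldehyde to the carboxylic acid, incomplete conversion and retention of colloidal selenium may spoil the Riley oxidation. The fallback sets out from 1 and builds the C2 carbon at the ester level. Claisen condensation with diethyl oxalate (NaOEt, EtOH, reflux; then HCl, AcOH) should give ethyl 6,7-dimethoxy-4-oxo-4H-chromene-2-carboxylate F4. Chemoselective reduction of the activated ester (NaBH4, MeOH, 0 °C) gives 2-(hydroxymethyl)-6,7-dimethoxy-4H-chromen-4-one F5. Oxidation with activated MnO2 (CH2Cl2, rt) comes back to the route at 4.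

**Further compounds**

F1 | step 4 | (E)-2-[2-(4-hydroxy-3-methoxyphenyl)ethenyl]-6,7-dimethoxy-4H-chromen-4-one | COc1cc(/C=C/c2cc(=O)c3cc(OC)c(OC)cc3o2)ccc1O
F2 | step 3 | 2-[2-(dimethylamino)ethyl]-6,7-dimethoxy-4H-chromen-4-one | CN(C)CCc1cc(=O)c2cc(OC)c(OC)cc2o1
F3 | step 3 | 2-(6,7-dimethoxy-4-oxo-4H-chromen-2-yl)-N,N,N-trimethylethan-1-aminium iodide | C[N+](C)(C)CCc1cc(=O)c2cc(OC)c(OC)cc2o1.[I-]
F4 | step 2 | ethyl 6,7-dimethoxy-4-oxo-4H-chromene-2-carboxylate | CCOC(=O)c1cc(=O)c2cc(OC)c(OC)cc2o1
F5 | step 2 | 2-(hydroxymethyl)-6,7-dimethoxy-4H-chromen-4-one | OCc1cc(=O)c2cc(OC)c(OC)cc2o1
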